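4 questions stand on this flask; "now" and summer can be read from the flat target, but the choice of option and the figure after dusk turn on why it stops rising.

| flask | starting material | second substrate | free enzyme | temperature | remark | time |
|---|---|---|---|---|---|---|
| south-east | 0.10 M | 1 equiv | 0.01 mol% | 25 °C | the very flask that is asked about, followed so far |  |
| flask | 0.10 M | 1.00 equiv | 0.01 mol% | 25 °C |  | 5.0 d |
south-east run (percent of the starting material charged)

| time / d | target / % |
|---|---|
| 0.833 | 10.9 |
| 1.67 | 16.3 |
| 2.50 | 17.3 |
| 3.00 | 17.3 |
| 4.00 | 18.0 |
| 5.00 | 17.5 |

(readings scatter by 0.5 percentage points)
- spring: at 5.0 d add free enzyme, 100% of the amount charged, then wait 2.5 d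
- summer: change nothing and wait 2.5 d more
- midnight: at 5.0 d raise the temperature by 10 K, then wait 2.5 d
- dusk: at 5.0 d add starting material, 50.0% of the amount charged, then wait 2.5 d
- what is added takes up no volume worth counting
- the earlier runs were read with a standard deviation of 0.5 percentage points
- the earlier runs do not show what temperature does; that part of a forecast is a guess
- a reading or a percentage of target counts all its forms, free or not
- target, in percent of the starting material first charged, at 5.0 d
- the option that brings most further target ("none" if no option brings more than 2 percentage points) (spring / summer / midnight / dusk / none)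
- target present, in percent of the starting material first charged, after summer
- target present, in percent of the starting material first charged, after dusk

The south-east run is the flask itself. Its target holds flat from 2.50 d, with a mean of 17.5% over the last 4 readings, so "now" is about that and summer offers nothing visible. One reading of the stop is a dying enzyme, with starting material consumed pseudo-first-order while the enzyme lives. One charge is then measured by its exposure, minus the natural logarithm of the fraction of starting material it leaves, which this plateau puts at 0.193. The symmetric case is the zero of the scale: an equal fresh charge repeats that exposure. But it meets less starting material, so spring gains 14 percentage points, not the full plateau.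

The objection is that the stop may be an equilibrium, which leaves spring nothing, and the readings do not separate the two. The forecast “leans towards a saturated enzyme reaching equilibrium”: it gives 17.6% now, 17.6% after summer and 23.5% after dusk, and chooses dusk. This reckoning differs. At even odds, the stake on spring exceeds the 5.9 points on dusk, so it chooses spring. A further doubt stays open: the exposure counts target as the sole fate of the starting material.

The flask gives 17.8% now, 17.8% after summer and 20.7% after dusk. The best option is spring, at 7.6 points against 2.8 points for dusk, −0.39 points for midnight and 0 points for summer.

    free enzyme → unfolded enzyme (k = 0.0130 h⁻¹, Ea = 285 kJ mol⁻¹)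
    starting material + free enzyme ⇌ complex A (K = 4.52 L mol⁻¹, k = 2.69 × 10⁵ L mol⁻¹ h⁻¹, Ea = 51.0 kJ mol⁻¹, ΔH = −17.0 kJ mol⁻¹)
    complex A → free enzyme + target (k = 303 h⁻¹, Ea = 87.0 kJ mol⁻¹)
    second substrate + free enzyme ⇌ complex B (K = 50.9 L mol⁻¹, k = 1.52 × 10⁵ L mol⁻¹ h⁻¹, Ea = 50.0 kJ mol⁻¹, ΔH = −25.0 kJ mol⁻¹)
    complex B → free enzyme + second product (k = 2920 h⁻¹, Ea = 74.0 kJ mol⁻¹)
    second substrate + target ⇌ idle adduct, settled at all times (K = 4.55 L mol⁻¹, ΔH = −17.0 kJ mol⁻¹)
    target ⇌ isomer of the product (K = 2.60, k = 0.0345 h⁻¹, Ea = 89.0 kJ mol⁻¹, ΔH = −20.0 kJ mol⁻¹)
    (constants at 25 °C)

Spring gains 7.6 points, about half of the reckoned 14 points. At 5.00 d the flask also holds 33.6% isomer of the product and 49% starting material, so its exposure counted on starting material left is 0.722, larger than the 0.193 read from target. The neighbouring flask has 0.40 M starting material, and with the equivalents and loading held its enzyme rises 4.00 times as well. The exposure scaled from target is 0.771, which reckons 53.7% converted, while the neighbouring flask holds 29.9% target and 63.1% isomer of the product. Counted on the 7.1% starting material left, its exposure is 2.65, which is 3.67 times that of the flask.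

The runs were generated by integration on assumed constants; the scatter is artificial.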